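**Retrosynthetic overview**

- The two C–Me stereocentres are mirror-related across the central carbonyl, so both are set from one sacrificial carbinol placed on that pseudo-mirror plane and then oxidised away; no aldol and no late pyranone cyclisation of a polyketone is used.
- Central ketone ⇐ secondary alcohol ⇐ two-fold hydroxyl-directed hydrogenation of a bis(1-pyranonylvinyl) carbinol.
- That dienol ⇐ enantioselective Ni/Cr alkenyl–aldehyde coupling of a ring A 2-pyranonylacrolein with a ring B 1-pyranonylvinyl triflate; this is the only enantio-determining step.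
- Ring order: ring A (as 2,3,5,6-tetramethyl-4-pyranone) and ring B (as 2,6-diethyl-3,5-dimethyl-4-pyranone) are each made first, in one step from pentan-3-one; all later chemistry is side-chain work through vinylogous enolates.

Assumption: reagents that leave no atoms other than hydrogen in a product (bases, oxidants, catalysts, ligand, H2) are named under Conditions and carry no number.

Assumption: ligand L* in step 9 is N-[2-((4R)-4-isopropyl-4,5-dihydro-1,3-oxazol-2-yl)-6-methylphenyl]methanesulfonamide, taken to give Re-face addition; if a pilot run shows Si-face addition, its antipode (from L-valinol) is used and nothing else changes.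

**Route**

Step 1
Reactants: 1 pentan-3-one; 2 acetic acid
Product: 3 2,3,5,6-tetramethyl-4H-pyran-4-one
Conditions: AcOH (3 equiv), PPA, 130 °C
Reagents that add atoms: acetic acid, CC(=O)O
Why: in PPA the ketone is C-acylated at both α-carbons and the resulting tricarbonyl array cyclodehydrates in the same pot (ketone–carboxylic acid γ-pyrone condensation), giving ring A as a symmetrical tetraalkyl pyranone.

Step 2
Reactants: 3 2,3,5,6-tetramethyl-4H-pyran-4-one; 4 1-iodobutane
Product: 6 2,3,5-trimethyl-6-pentyl-4H-pyran-4-one, via lithium dienolate 5 (not isolated)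
Conditions: LiN(SiMe3)2 (1.05 equiv), THF, −78 °C; then n-BuI, DMPU, −78 to 0 °C
Reagents that add atoms: 1-iodobutane, CCCCI
Why: only the 2-/6-methyl groups are vinylogously acidified, and the γ-enolate 5 is alkylated at its exocyclic carbon by the primary iodide (vinylogous enolate alkylation), the symmetry of 3 making mono-butylation unambiguous.

Step 3
Reactants: 6 2,3,5-trimethyl-6-pentyl-4H-pyran-4-one; 7 ethyl formate
Product: 9 2-(3,5-dimethyl-4-oxo-6-pentyl-4H-pyran-2-yl)acetaldehyde, via lithium dienolate 8 (not isolated)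
Conditions: LiN(SiMe3)2 (2.2 equiv), THF, −78 °C; then HCO2Et, −78 to −20 °C; aq. NH4Cl
Reagents that add atoms: ethyl formate, CCOC=O
Why: kinetic deprotonation of the unhindered 2-methyl group is faster than that of the pentyl α-CH2, and Claisen formylation of γ-enolate 8 is driven forward because the second equivalent of base stores the product as its stabilised enolate until the quench.

Step 4
Reactants: 9 2-(3,5-dimethyl-4-oxo-6-pentyl-4H-pyran-2-yl)acetaldehyde; 10 formaldehyde (37% aqueous)
Product: 11 2-(3,5-dimethyl-4-oxo-6-pentyl-4H-pyran-2-yl)prop-2-enal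
Conditions: aq. CH2O, pyrrolidine (10 mol%), EtCO2H (10 mol%), i-PrOH, 45 °C; used at once
Reagents that add atoms: formaldehyde, C=O
Why: amine-catalysed Mannich condensation followed by β-elimination of the amine (organocatalytic aldehyde α-methylenation) turns the activated CH2 into the exo-methylene, and the enal is carried forward in solution because 2-substituted acroleins dimerise on storage.

Step 5
Reactants: 1 pentan-3-one; 12 propanoic acid
Product: 13 2,6-diethyl-3,5-dimethyl-4H-pyran-4-one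
Conditions: EtCO2H (3 equiv), PPA, 110 °C
Reagents that add atoms: propanoic acid, CCC(=O)O
Why: the same PPA ketone–acid γ-pyrone condensation as in step 1, now with propanoic acid, gives ring B with both ethyl groups in place in one operation.

Step 6
Reactants: 13 2,6-diethyl-3,5-dimethyl-4H-pyran-4-one; 14 2-(benzenesulfonyl)-3-phenyloxaziridine
Product: 16 2-ethyl-6-(1-hydroxyethyl)-3,5-dimethyl-4H-pyran-4-one (racemic), via potassium dienolate 15 (not isolated)
Conditions: KN(SiMe3)2 (1.1 equiv), THF, −78 °C; then oxaziridine 14; aq. NH4Cl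
Reagents that add atoms: 2-(benzenesulfonyl)-3-phenyloxaziridine, O=S(=O)(c1ccccc1)N1OC1c1ccccc1
Why: the two ethyl groups of 13 are equivalent, and the potassium γ-enolate 15 is hydroxylated at its exocyclic carbon by the N-sulfonyloxaziridine (Davis enolate oxidation), the new carbinol being racemic and erased in step 7.

Step 7
Reactants: 16 2-ethyl-6-(1-hydroxyethyl)-3,5-dimethyl-4H-pyran-4-one
Product: 17 2-acetyl-6-ethyl-3,5-dimethyl-4H-pyran-4-one
Conditions: DMP (1.2 equiv), CH2Cl2, 0 °C to rt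
Reagents that add atoms: none
Why: Dess–Martin oxidation converts the secondary allylic-type alcohol into the methyl ketone under neutral conditions that leave the pyranone untouched.

Step 8
Reactants: 17 2-acetyl-6-ethyl-3,5-dimethyl-4H-pyran-4-one; 18 N-phenylbis(trifluoromethanesulfonimide)
Product: 20 1-(6-ethyl-3,5-dimethyl-4-oxo-4H-pyran-2-yl)ethenyl trifluoromethanesulfonate, via potassium enolate 19 (not isolated)
Conditions: KN(SiMe3)2 (1.05 equiv), THF, −78 °C; then PhNTf2, −78 to 0 °C
Reagents that add atoms: N-phenylbis(trifluoromethanesulfonimide), O=S(=O)(N(c1ccccc1)S(=O)(=O)C(F)(F)F)C(F)(F)F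
Why: the acetyl methyl (α to a ketone) is more acidic than the vinylogous 6-ethyl CH2, so enolate 19 forms selectively and is O-sulfonylated by PhNTf2 (enol triflate formation).

Step 9
Reactants: 11 2-(3,5-dimethyl-4-oxo-6-pentyl-4H-pyran-2-yl)prop-2-enal; 20 1-(6-ethyl-3,5-dimethyl-4-oxo-4H-pyran-2-yl)ethenyl trifluoromethanesulfonate
Product: 22 (3R)-2-(3,5-dimethyl-4-oxo-6-pentyl-4H-pyran-2-yl)-4-(6-ethyl-3,5-dimethyl-4-oxo-4H-pyran-2-yl)penta-1,4-dien-3-ol, via alkenylchromium dichloride 21 (not isolated)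
Conditions: CrCl2 (4 equiv), NiCl2 (5 mol%), L* (4.4 equiv), Et3N (4.4 equiv), THF, 0 °C to rt; aqueous work-up
Reagents that add atoms: none
Why: zerovalent nickel inserts into the C–OTf bond and hands the alkenyl group to trivalent chromium, and the ligand-bound alkenylchromium 21 adds 1,2 to the aldehyde only (asymmetric Nozaki–Hiyama–Kishi coupling), the chiral sulfonamide ligand directing attack to the Re face so that the (R)-carbinol, the single stereocentre that controls the rest of the route, is set here.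

Step 10
Reactants: 22 (3R)-dienol
Product: 23 (2R,3R,4S)-2-(3,5-dimethyl-4-oxo-6-pentyl-4H-pyran-2-yl)-4-(6-ethyl-3,5-dimethyl-4-oxo-4H-pyran-2-yl)pentan-3-ol (C2 carries ring A, C4 carries ring B; both methyl groups anti to the hydroxyl)
Conditions: H2 (70 bar), [Rh(nbd)(dppb)]BF4 (10 mol%), CH2Cl2, rt
Reagents that add atoms: none
Why: the hydroxyl binds the cationic rhodium and each 1,1-disubstituted alkene is reduced inside the chelate from the face that avoids A(1,2) and A(1,3) strain (hydroxyl-directed homogeneous hydrogenation), so both new methyl-bearing centres form anti to the OH, giving (2R) and (4S) in one operation, while the high hydrogen pressure suppresses allylic alcohol isomerisation.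

Step 11
Reactants: 23 (2R,3R,4S)-alcohol
Product: 24 (2S,4R)-2-(3,5-dimethyl-4-oxo-6-pentyl-4H-pyran-2-yl)-4-(6-ethyl-3,5-dimethyl-4-oxo-4H-pyran-2-yl)pentan-3-one
Conditions: DMP (1.5 equiv), pyridine, CH2Cl2, 0 °C, 1 h; cold Na2S2O3/NaHCO3 wash, chromatography on deactivated silica
Reagents that add atoms: none
Why: buffered Dess–Martin oxidation removes the relay carbinol under non-enolising conditions, so the two α-centres are untouched and their descriptors change from (2R,4S) to (2S,4R) only because C3 gains CIP priority as a carbonyl.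

**Compound list**

1 | pentan-3-one | CCC(=O)CC | starting material
2 | acetic acid | CC(=O)O | starting material
3 | 2,3,5,6-tetramethyl-4H-pyran-4-one | Cc1oc(C)c(C)c(=O)c1C | intermediate
4 | 1-iodobutane | CCCCI | starting material
5 | lithium 3,5,6-trimethyl-2-methylidene-2H-pyran-4-olate (γ-enolate of 3, formed in the flask) | C=C1OC(C)=C(C)C(O[Li])=C1C | intermediate
6 | 2,3,5-trimethyl-6-pentyl-4H-pyran-4-one | CCCCCc1oc(C)c(C)c(=O)c1C | intermediate
7 | ethyl formate | CCOC=O | starting material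
8 | lithium 3,5-dimethyl-2-methylidene-6-pentyl-2H-pyran-4-olate (γ-enolate of 6, formed in the flask) | C=C1OC(CCCCC)=C(C)C(O[Li])=C1C | intermediate
9 | 2-(3,5-dimethyl-4-oxo-6-pentyl-4H-pyran-2-yl)acetaldehyde | CCCCCc1oc(CC=O)c(C)c(=O)c1C | intermediate
10 | formaldehyde | C=O | starting material
11 | 2-(3,5-dimethyl-4-oxo-6-pentyl-4H-pyran-2-yl)prop-2-enal | CCCCCc1oc(C(=C)C=O)c(C)c(=O)c1C | intermediate
12 | propanoic acid | CCC(=O)O | starting material
13 | 2,6-diethyl-3,5-dimethyl-4H-pyran-4-one | CCc1oc(CC)c(C)c(=O)c1C | intermediate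
14 | 2-(benzenesulfonyl)-3-phenyloxaziridine (racemic, trans) | O=S(=O)(c1ccccc1)N1OC1c1ccccc1 | starting material
15 | potassium 6-ethyl-2-ethylidene-3,5-dimethyl-2H-pyran-4-olate (γ-enolate of 13, formed in the flask) | CC=C1OC(CC)=C(C)C(O[K])=C1C | intermediate
16 | 2-ethyl-6-(1-hydroxyethyl)-3,5-dimethyl-4H-pyran-4-one (racemic) | CCc1oc(C(C)O)c(C)c(=O)c1C | intermediate
17 | 2-acetyl-6-ethyl-3,5-dimethyl-4H-pyran-4-one | CCc1oc(C(C)=O)c(C)c(=O)c1C | intermediate
18 | N-phenylbis(trifluoromethanesulfonimide) | O=S(=O)(N(c1ccccc1)S(=O)(=O)C(F)(F)F)C(F)(F)F | starting material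
19 | potassium 1-(6-ethyl-3,5-dimethyl-4-oxo-4H-pyran-2-yl)ethen-1-olate (formed in the flask) | C=C(O[K])c1oc(CC)c(C)c(=O)c1C | intermediate
20 | 1-(6-ethyl-3,5-dimethyl-4-oxo-4H-pyran-2-yl)ethenyl trifluoromethanesulfonate | CCc1oc(C(=C)OS(=O)(=O)C(F)(F)F)c(C)c(=O)c1C | intermediate
21 | dichloro[1-(6-ethyl-3,5-dimethyl-4-oxo-4H-pyran-2-yl)ethenyl]chromium (trivalent chromium, ligand L* omitted, formed in the flask) | CCc1oc(C(=C)[Cr](Cl)Cl)c(C)c(=O)c1C | intermediate
22 | (3R)-2-(3,5-dimethyl-4-oxo-6-pentyl-4H-pyran-2-yl)-4-(6-ethyl-3,5-dimethyl-4-oxo-4H-pyran-2-yl)penta-1,4-dien-3-ol | CCCCCc1oc(C(=C)[C@H](O)C(=C)c2oc(CC)c(C)c(=O)c2C)c(C)c(=O)c1C | intermediate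
23 | (2R,3R,4S)-2-(3,5-dimethyl-4-oxo-6-pentyl-4H-pyran-2-yl)-4-(6-ethyl-3,5-dimethyl-4-oxo-4H-pyran-2-yl)pentan-3-ol | CCCCCc1oc([C@H](C)[C@H](O)[C@H](C)c2oc(CC)c(C)c(=O)c2C)c(C)c(=O)c1C | intermediate
24 | (2S,4R)-2-(3,5-dimethyl-4-oxo-6-pentyl-4H-pyran-2-yl)-4-(6-ethyl-3,5-dimethyl-4-oxo-4H-pyran-2-yl)pentan-3-one (CNP0268096.4) | CCCCCc1oc([C@H](C)C(=O)[C@H](C)c2oc(CC)c(C)c(=O)c2C)c(C)c(=O)c1C | target

**Step count and risks**

Total step count: 11. Longest linear sequence: 7 steps (1, 2, 3, 4, 9, 10, 11; the ring B branch 5, 6, 7, 8, 9, 10, 11 is equally long).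

Risk A, concerning step 9. The coupling must give high enantioselectivity with two labile partners, and the product ee is the ee of the target because nothing later can upgrade it. The fallback sets out from 20 and changes the metal and the mode of asymmetric induction. Miyaura borylation (PdCl2(PPh3)2, PPh3, KOPh, B2pin2, toluene, 50 °C) gives 2-ethyl-3,5-dimethyl-6-[1-(4,4,5,5-tetramethyl-1,3,2-dioxaborolan-2-yl)ethenyl]-4H-pyran-4-one F2. Boron-to-zinc exchange with Et2Zn in toluene gives ethyl[1-(6-ethyl-3,5-dimethyl-4-oxo-4H-pyran-2-yl)ethenyl]zinc F3, used in solution. This adds to aldehyde 11 under amino alcohol catalysis ((+)-3-exo-morpholinoisoborneol, 5 mol%, −10 °C, the antipode chosen for Re-face addition) and comes back to the route at 22.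

Risk B, concerning step 10. Both alkenes must be reduced anti to the hydroxyl, and the pyranone carbonyls may slow the rhodium catalyst or allow isomerisation to a ketone. The all-syn alcohol would oxidise to the enantiomer of the target and the mixed isomer to the anti diastereomer, so 23 must be purified at this stage. The fallback replaces the chelation relay by Still-type acyclic steric control in hydroboration, which delivers hydrogen to the opposite alkene face and therefore needs the antipodal carbinol. It sets out from 11 (with 20), which are coupled as in step 9 but with the antipode of L* to give (3S)-2-(3,5-dimethyl-4-oxo-6-pentyl-4H-pyran-2-yl)-4-(6-ethyl-3,5-dimethyl-4-oxo-4H-pyran-2-yl)penta-1,4-dien-3-ol F4. 9-BBN (4 equiv, THF, 0 °C to rt; the hydroxyl is borylated transiently) gives (2R,3S,4S)-1,5-bis(9-borabicyclo[3.3.1]nonan-9-yl)-2-(3,5-dimethyl-4-oxo-6-pentyl-4H-pyran-2-yl)-4-(6-ethyl-3,5-dimethyl-4-oxo-4H-pyran-2-yl)pentan-3-ol F5. Oxidation with NaBO3·4H2O gives (2R,3S,4S)-2-(3,5-dimethyl-4-oxo-6-pentyl-4H-pyran-2-yl)-4-(6-ethyl-3,5-dimethyl-4-oxo-4H-pyran-2-yl)pentane-1,3,5-triol F6. I2, PPh3 and imidazole convert the two primary hydroxyls to give (2R,3S,4S)-2-(3,5-dimethyl-4-oxo-6-pentyl-4H-pyran-2-yl)-4-(6-ethyl-3,5-dimethyl-4-oxo-4H-pyran-2-yl)-1,5-diiodopentan-3-ol F7. Bu3SnH with AIBN in toluene at 80 °C gives (2R,3S,4S)-2-(3,5-dimethyl-4-oxo-6-pentyl-4H-pyran-2-yl)-4-(6-ethyl-3,5-dimethyl-4-oxo-4H-pyran-2-yl)pentan-3-ol F8, the C3 epimer of 23 with the same C2 and C4 centres. Oxidation as in step 11 comes back to the route at 24.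

Risk C, concerning step 3. Kinetic deprotonation must choose the 2-methyl group over the α-CH2 of the pentyl chain, and any formylation at the pentyl position is carried into an inseparable homologue. The fallback sets out from 6 and uses a thermal condensation under steric control instead of a kinetic enolate. Heating 6 with tert-butoxybis(dimethylamino)methane in DMF at 110 °C condenses only the unhindered methyl group and gives (E)-2-[2-(dimethylamino)ethenyl]-3,5-dimethyl-6-pentyl-4H-pyran-4-one F1. Hydrolysis (1 M HCl, THF, 0 °C) comes back to the route at 9.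

Further compounds
F1 | step 3 | (E)-2-[2-(dimethylamino)ethenyl]-3,5-dimethyl-6-pentyl-4H-pyran-4-one | CCCCCc1oc(/C=C/N(C)C)c(C)c(=O)c1C
F2 | step 9 | 2-ethyl-3,5-dimethyl-6-[1-(4,4,5,5-tetramethyl-1,3,2-dioxaborolan-2-yl)ethenyl]-4H-pyran-4-one | CCc1oc(C(=C)B2OC(C)(C)C(C)(C)O2)c(C)c(=O)c1C
F3 | step 9 | ethyl[1-(6-ethyl-3,5-dimethyl-4-oxo-4H-pyran-2-yl)ethenyl]zinc | CC[Zn]C(=C)c1oc(CC)c(C)c(=O)c1C
F4 | step 10 | (3S)-2-(3,5-dimethyl-4-oxo-6-pentyl-4H-pyran-2-yl)-4-(6-ethyl-3,5-dimethyl-4-oxo-4H-pyran-2-yl)penta-1,4-dien-3-ol | CCCCCc1oc(C(=C)[C@@H](O)C(=C)c2oc(CC)c(C)c(=O)c2C)c(C)c(=O)c1C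
F5 | step 10 | (2R,3S,4S)-1,5-bis(9-borabicyclo[3.3.1]nonan-9-yl)-2-(3,5-dimethyl-4-oxo-6-pentyl-4H-pyran-2-yl)-4-(6-ethyl-3,5-dimethyl-4-oxo-4H-pyran-2-yl)pentan-3-ol | CCCCCc1oc([C@H](CB2C3CCCC2CCC3)[C@@H](O)[C@H](CB2C3CCCC2CCC3)c2oc(CC)c(C)c(=O)c2C)c(C)c(=O)c1C
F6 | step 10 | (2R,3S,4S)-2-(3,5-dimethyl-4-oxo-6-pentyl-4H-pyran-2-yl)-4-(6-ethyl-3,5-dimethyl-4-oxo-4H-pyran-2-yl)pentane-1,3,5-triol | CCCCCc1oc([C@H](CO)[C@@H](O)[C@H](CO)c2oc(CC)c(C)c(=O)c2C)c(C)c(=O)c1C
F7 | step 10 | (2R,3S,4S)-2-(3,5-dimethyl-4-oxo-6-pentyl-4H-pyran-2-yl)-4-(6-ethyl-3,5-dimethyl-4-oxo-4H-pyran-2-yl)-1,5-diiodopentan-3-ol | CCCCCc1oc([C@H](CI)[C@@H](O)[C@H](CI)c2oc(CC)c(C)c(=O)c2C)c(C)c(=O)c1C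
F8 | step 10 | (2R,3S,4S)-2-(3,5-dimethyl-4-oxo-6-pentyl-4H-pyran-2-yl)-4-(6-ethyl-3,5-dimethyl-4-oxo-4H-pyran-2-yl)pentan-3-ol | CCCCCc1oc([C@H](C)[C@@H](O)[C@H](C)c2oc(CC)c(C)c(=O)c2C)c(C)c(=O)c1C
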